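Ring B (chromane numbering) is read as a cyclic pseudo-ester. C8a is the acyl-like carbon of the vinylogous ester O1–C8a=C4a–C5=O in ring A, C4 is its vinylogous cation site, and C2 is an aldehyde carbon. The route rests on a [3+3] union of C4–C4a–C8a with the O1–C2–C3 unit of isovaleraldehyde. The precursor is a racemic ring A block that carries methoxy leaving groups on C4 and C8a. In one flask a chiral counteranion steers attack of the aldehyde enol silane on the C4 cation (C3–C4). The aldehyde oxygen then displaces the C8a methoxide (O1–C8a) and closes ring B. Syncarpic acid (ring C) finally replaces the anomeric methoxy group.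

Key step: step 6

Remark: atoms are numbered O1, C2, C3, C4, C4a, C5 to C8, C8a; ring A is the fused tetramethylcyclohexenedione, ring B the dihydropyran, ring C the pendant enolised trione.
Assumption: the sense of induction of the chiral acid in step 6 cannot be derived from a model, so the antipode that gives the 4S series is fixed by one test run.

Step 1
Reactants: 1 phloroglucinol; 2 3-methylbutanoyl chloride
Product: 3 phlorisovalerophenone
Conditions: AlCl3 (3.5 equiv), CH2Cl2/MeNO2, 40 °C; aq. HCl work-up
Reagents that add atoms: none
Why: Friedel–Crafts acylation of the very electron-rich arene, which should stop after one acyl group because the chelated aryl ketone is deactivated; no stereocenter is formed.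

Step 2
Reactants: 3 phlorisovalerophenone
Product: 4 leptospermone
Conditions: NaOMe, MeI (excess), MeOH, reflux; then aq. HCl
Reagents that add atoms: iodomethane, CI
Why: Exhaustive dearomative C-methylation of an acylphloroglucinol (enolate alkylation), in which the two free ring carbons are each methylated twice while the acyl-bearing carbon stays untouched because the product rests as its hindered, stabilised triketonate.

Step 3
Reactants: 4 leptospermone
Product: 5 leptospermone ring methyl enol ether
Conditions: Me2SO4, K2CO3, acetone, reflux
Reagents that add atoms: dimethyl sulfate, COS(=O)(=O)OC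
Why: Williamson-type O-alkylation of the triketonate with a hard methylating agent, in which K+ should be chelated between the side-chain oxygen and one ring oxygen, so that the free ring oxygen is methylated and crowding blocks C-methylation.

Step 4
Reactants: 5 leptospermone ring methyl enol ether
Product: 7 racemic bis-methyl ether, via carbinol 6 (not isolated)
Conditions: NaBH4, CeCl3·7H2O, MeOH, −40 °C; then methanolic HCl to pH 2, 0 °C
Reagents that add atoms: methanol, CO
Why: Luche 1,2-reduction of the only carbonyl that no CMe2 group flanks, followed by SN1 methanolysis of the carbinol through the vinylogous oxocarbenium ion; C4 forms as a racemate on purpose, because step 6 erases it.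

Step 5
Reactants: 8 isovaleraldehyde
Product: 9 (Z)-enol silane of isovaleraldehyde
Conditions: Me3SiCl, Et3N, DMF, 80 °C; distillation
Reagents that add atoms: chlorotrimethylsilane, C[Si](C)(C)Cl
Why: Silyl enol ether formation by amine-mediated enolisation and O-silylation under equilibrating conditions should favour the Z isomer, and the geometry is not decisive because C3 is equilibrated later.

Step 6
Reactants: 7 racemic bis-methyl ether; 9 (Z)-enol silane of isovaleraldehyde
Product: 13 bicyclic methyl acetal (3S,4S; C2 anomers), via oxocarbenium ion 10 (not isolated), via aldehyde 11 (not isolated), via hemiacetal 12 (not isolated)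
Conditions: BINOL-derived imidodiphosphorimidate acid (IDPi, N-triflyl, 5 mol %), toluene, −60 °C; then K2CO3 (0.3 equiv), MeOH, −20 to 20 °C, same flask
Reagents that add atoms: methanol, CO
Why: Proposed new method: the acid is silylated by 9 and the silylium ion pair abstracts the C4 methoxy group of racemic 7 as Me3SiOMe, so that both enantiomers give the same planar vinylogous oxocarbenium ion 10, which C3 of 9 attacks at C4 to give aldehyde 11 and to pass the silyl group on. After the switch to K2CO3/MeOH, methoxide adds to the aldehyde, and the alkoxide oxygen O1 of hemiacetal 12 adds to C8a and expels the C8a methoxide, so ring B closes by a 6-endo-trig addition–elimination that regenerates methoxide. The closest known reaction types are the IDPi/silylium-catalysed substitutions of lactol acetates and N,O-acetal methyl ethers with enol silanes or silyl ketene acetals, and the isomerisation of δ-oxo esters into cyclic pseudo-esters. C4 (S) is set by the chiral anion that shields one face of 10; C3 (S) is set under thermodynamic control, because 11 epimerises through its enolate, the ring closure is reversible, and the 3,4-trans isomer with both alkyl groups axial avoids the clash of an equatorial isobutyl group with C5=O; C2 forms as anomers that step 8 erases. The step needs attack at C4 rather than C8a, which the C8 gem-dimethyl group secures, and it needs O1 rather than a ring A oxygen as the ring-closing nucleophile, which the methyl cap on C8a and the basic medium secure, since only O1 is anionic there. Proton loss from 10 is reversible under the strong acid, and the capped ring A cannot undergo retro-Michael cleavage, so C4 should not be scrambled.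

Step 7
Reactants: 4 leptospermone
Product: 14 syncarpic acid
Conditions: 6 M aq. HCl, reflux
Reagents that add atoms: none
Why: Acid-catalysed retro-Claisen deacylation of the β-triketone, in which water attacks the only unhindered carbonyl (the side-chain one) and the stabilised ring enol leaves.

Step 8
Reactants: 13 bicyclic methyl acetal; 14 syncarpic acid
Product: 16 ericifolione, via alkylidene 15 (not isolated)
Conditions: TsOH·H2O (10 mol %), CH2Cl2, 5 Å MS, 25 °C
Reagents that add atoms: none
Why: Acid-catalysed exchange of the anomeric methoxy group for the nucleophilic carbon of 14 (Knoevenagel-type condensation at the acetal carbon, then oxa-Michael closure through 15) is reversible only at O1–C2, so C2 should settle under thermodynamic control as 2R with bulky ring C equatorial and cis to the axial C3 isopropyl group, while C3 and C4 keep the trans-diaxial arrangement and O1–C8a stays intact.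

Compound list
1 | phloroglucinol | Oc1cc(O)cc(O)c1 | starting material
2 | 3-methylbutanoyl chloride | CC(C)CC(=O)Cl | starting material
3 | phlorisovalerophenone, 1-(2,4,6-trihydroxyphenyl)-3-methylbutan-1-one | CC(C)CC(=O)c1c(O)cc(O)cc1O | intermediate
4 | leptospermone | CC(C)CC(=O)C1=C(O)C(C)(C)C(=O)C(C)(C)C1=O | intermediate
5 | 3-methoxy-4,4,6,6-tetramethyl-2-(3-methylbutanoyl)cyclohex-2-ene-1,5-dione | CC(C)CC(=O)C1=C(OC)C(C)(C)C(=O)C(C)(C)C1=O | intermediate
6 | 2-(1-hydroxy-3-methylbutyl)-3-methoxy-4,4,6,6-tetramethylcyclohex-2-ene-1,5-dione, racemic | CC(C)CC(O)C1=C(OC)C(C)(C)C(=O)C(C)(C)C1=O | intermediate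
7 | 3-methoxy-2-(1-methoxy-3-methylbutyl)-4,4,6,6-tetramethylcyclohex-2-ene-1,5-dione, racemic | CC(C)CC(OC)C1=C(OC)C(C)(C)C(=O)C(C)(C)C1=O | intermediate
8 | isovaleraldehyde | CC(C)CC=O | starting material
9 | (Z)-trimethyl(3-methylbut-1-enyloxy)silane | CC(C)/C=C\O[Si](C)(C)C | intermediate
10 | O-methylated 2-(3-methylbutylidene)syncarpic acid cation (vinylogous oxocarbenium ion, paired with the chiral anion) | CC(C)CC=C1C(=[O+]C)C(C)(C)C(=O)C(C)(C)C1=O | intermediate
11 | (2S,3S)-3-(2-methoxy-3,3,5,5-tetramethyl-4,6-dioxocyclohex-1-enyl)-5-methyl-2-(propan-2-yl)hexanal | O=C[C@@H](C(C)C)[C@H](CC(C)C)C1=C(OC)C(C)(C)C(=O)C(C)(C)C1=O | intermediate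
12 | methyl hemiacetal of 11 | COC(O)[C@@H](C(C)C)[C@H](CC(C)C)C1=C(OC)C(C)(C)C(=O)C(C)(C)C1=O | intermediate
13 | (3S,4S)-2-methoxy-6,6,8,8-tetramethyl-4-(2-methylpropyl)-3-(propan-2-yl)-3,4-dihydro-2H-chromene-5,7(6H,8H)-dione, C2 anomers | CC(C)C[C@@H]1C2=C(OC(OC)[C@H]1C(C)C)C(C)(C)C(=O)C(C)(C)C2=O | intermediate
14 | syncarpic acid (enol form) | CC1(C)C(=O)C=C(O)C(C)(C)C1=O | intermediate
15 | ring-opened alkylidene: ring C ylidene at C2, ring A as free enol, C3 and C4 as in 13 | CC(C)C[C@H](C1=C(O)C(C)(C)C(=O)C(C)(C)C1=O)[C@H](C(C)C)C=C2C(=O)C(C)(C)C(=O)C(C)(C)C2=O | intermediate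
16 | ericifolione (2R,3S,4S) | CC(C)C[C@@H]1C2=C(O[C@@H](C3=C(O)C(C)(C)C(=O)C(C)(C)C3=O)[C@H]1C(C)C)C(C)(C)C(=O)C(C)(C)C2=O | target

Total step count: 8. Longest linear sequence: 6 (steps 1, 2, 3, 4, 6, 8).

Steps most likely to fail

Risk 1, step 6. Facial discrimination inside the ion pair may be weak, proton loss from the cation may drain material, or ring closure at the crowded C8a may be slow. The fallback sets out from 7 and 9 and gives up catalytic induction for resolution. The substitution is run with achiral Me3SiOTf (5 mol %) in CH2Cl2 at −78 °C, a known Mukaiyama-type alkylation of enol silanes with acetal-type methyl ethers. It is finished with K2CO3/MeOH in the same flask, which should give the racemic 3,4-trans bicyclic methyl acetal F1. Acid-catalysed acetal exchange with (−)-menthol gives diastereomeric acetals, from which the (3S,4S) menthyl acetal F2 is separated by chromatography or crystallisation. Methanolysis (camphorsulfonic acid, MeOH) comes back to the route at 13.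

Risk 2, step 3. Methylation may occur at the side-chain oxygen or at carbon instead of at the ring oxygen. The fallback sets out from 14 and builds the side chain after the cap is in place. Etherification (MeOH, HC(OMe)3, TsOH) gives syncarpic acid methyl ether F3, in which no side-chain oxygen competes. Iodination of the free vinylic carbon (NIS, MeCN) gives the iodoenone F4. Nozaki–Hiyama–Kishi coupling with 8 (CrCl2, NiCl2 cat., DMF) comes back to the route at 6, which enters the methanolysis stage of step 4.

Risk 3, step 8. Substitution at the crowded C2 may be sluggish, or a second molecule of syncarpic acid may add to the ring-opened form. The fallback sets out from 13 and replaces substitution at the acetal by a carbonyl condensation. Mild hydrolysis (aq. AcOH, THF) gives the lactol F5. Its open aldehyde form is condensed with one equivalent of 14 under ethylenediammonium diacetate (Knoevenagel condensation), passes through 15, and comes back to the route at 16 after oxa-Michael closure.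

Further compounds
F1 | step 6 | racemic 3,4-trans bicyclic methyl acetal | CC(C)CC1C2=C(OC(OC)C1C(C)C)C(C)(C)C(=O)C(C)(C)C2=O
F2 | step 6 | (3S,4S) bicyclic (1R,2S,5R)-menthyl acetal | CC(C)C[C@@H]1C2=C(OC(O[C@@H]3C[C@H](C)CC[C@H]3C(C)C)[C@H]1C(C)C)C(C)(C)C(=O)C(C)(C)C2=O
F3 | step 3 | syncarpic acid methyl ether, 5-methoxy-2,2,6,6-tetramethylcyclohex-4-ene-1,3-dione | COC1=CC(=O)C(C)(C)C(=O)C1(C)C
F4 | step 3 | 2-iodo-3-methoxy-4,4,6,6-tetramethylcyclohex-2-ene-1,5-dione | IC1=C(OC)C(C)(C)C(=O)C(C)(C)C1=O
F5 | step 8 | (3S,4S) bicyclic lactol, C2 anomers | CC(C)C[C@@H]1C2=C(OC(O)[C@H]1C(C)C)C(C)(C)C(=O)C(C)(C)C2=O
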